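**Strategy**

The target is traced back to the 8,26-epoxide of C2-symmetric α-onocerin (onocerane numbering), whose biomimetic epoxide–olefin–ether cascade builds the seven-membered ring and the ether bridge. Both trans-decalins are made together, against the biosynthetic direction: Ph3PAuNTf2 activates a terminal alkyne (C6≡C7, on C8), the E-C5=C10 alkene closes ring B through the bond from C5 (ring-fusion CH beside CMe2) to C6 (ring B CH2), and a Z-vinylsilane (C1) captures the C10 cation to close ring A. This exploits the unfunctionalised C6–C7 bridge and the twofold symmetry. The precursor is an acyclic bis(1,5-enyne) with C8/C9 set by Ireland–Claisen rearrangement.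

Key step: step 11

Remark: onocerane numbering is used throughout (half 1: C1–C10; half 2: C13–C22; link C11–C12). The two decalin halves of the target are homochiral, so compounds 3–20 are C2-symmetric and every operation up to step 13 acts on both ends. Each such step therefore consumes two molecules of its reagent per molecule of substrate (catalyst loadings are per end). In steps 1 and 2 the two-directional partner is a numbered starting material; its first molecule stands under the reactants and its second under the reagents that add atoms. In step 2 the promoter enantiomer is the one that adds to the Si face of each aldehyde (R carbinols); this is assumed to be the L-valine-derived one.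

**Step 1**
Reactants: 1 hexa-1,5-diene; 2 methacrolein (two molecules per molecule of 1; used in excess)
Product: 3 (2E,6E)-2,7-dimethylocta-2,6-dienedial
Conditions: second-generation Grubbs catalyst (5 mol %), CH2Cl2, 40 °C
Reagents that add atoms: methacrolein (second molecule of 2), CC(=C)C=O
Why: Two-directional olefin cross-metathesis in which each terminal alkene of the diene takes up one molecule of methacrolein should give the trisubstituted enals as the thermodynamically favoured E isomers, driven by loss of two molecules of ethylene.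

**Step 2**
Reactants: 3 (2E,6E)-2,7-dimethylocta-2,6-dienedial; 4 1-methoxy-2-methyl-1-(trimethylsilyloxy)prop-1-ene (two molecules per molecule of 3)
Product: 6 dimethyl (3R,4E,8E,10R)-3,10-dihydroxy-2,2,4,9,11,11-hexamethyldodeca-4,8-dienedioate, via bis(trimethylsilyl ether) 5 (not isolated)
Conditions: oxazaborolidinone from N-tosyl-L-valine and BH3·THF (40 mol %), EtNO2, −78 °C; then 1 M HCl
Reagents that add atoms: 1-methoxy-2-methyl-1-(trimethylsilyloxy)prop-1-ene (second molecule of 4), COC(O[Si](C)(C)C)=C(C)C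
Why: Catalytic enantioselective Mukaiyama aldol addition of one ketene silyl acetal molecule to each conjugated aldehyde; catalyst-controlled Si-face attack sets the two carbinols (C5, C17) as R, and the double addition diverts the minor enantiomeric sense into a separable meso isomer.

**Step 3**
Reactants: 6 dimethyl (3R,4E,8E,10R)-3,10-dihydroxy-2,2,4,9,11,11-hexamethyldodeca-4,8-dienedioate
Product: 8 (5R,6E,10E,12R)-5,12-dihydroxy-4,4,6,11,13,13-hexamethyl-1,16-bis(trimethylsilyl)hexadeca-6,10-diene-1,15-diyne-3,14-dione, via bis(Weinreb amide) 7 (not isolated)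
Conditions: MeNH(OMe)·HCl, i-PrMgCl, THF, −20 °C; then Me3SiC≡CLi (from Me3SiC≡CH, n-BuLi), −78 to −20 °C; aq. NH4Cl
Reagents that add atoms: ethynyltrimethylsilane, C#C[Si](C)(C)C
Why: Alkoxide-assisted aminolysis of the esters to N-methoxy-N-methylamides followed by Weinreb ketone synthesis with a lithium acetylide, whose chelated tetrahedral intermediate should prevent over-addition; the ester has no α-hydrogen, so nothing can epimerise.

**Step 4**
Reactants: 8 (5R,6E,10E,12R)-5,12-dihydroxy-4,4,6,11,13,13-hexamethyl-1,16-bis(trimethylsilyl)hexadeca-6,10-diene-1,15-diyne-3,14-dione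
Product: 9 (5R,6E,10E,12R)-4,4,6,11,13,13-hexamethyl-3,14-dioxo-1,16-bis(trimethylsilyl)hexadeca-6,10-diene-1,15-diyne-5,12-diyl bis[(benzyloxy)acetate]
Conditions: BnOCH2COCl, pyridine, CH2Cl2, 0 °C
Reagents that add atoms: (benzyloxy)acetyl chloride, O=C(Cl)COCc1ccccc1
Why: O-Acylation of the allylic alcohols with an acid chloride; the quaternary carbon between carbinol and ketone rules out β-elimination, and capping the hydroxyl stops oxa-Michael closure onto the ynone.

**Step 5**
Reactants: 9 the bis[(benzyloxy)acetate] bis-ynone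
Product: 10 (3R,5R,6E,10E,12R,14R)-3,14-dihydroxy-4,4,6,11,13,13-hexamethyl-1,16-bis(trimethylsilyl)hexadeca-6,10-diene-1,15-diyne-5,12-diyl bis[(benzyloxy)acetate]
Conditions: Ru[(R,R)-TsNCH(Ph)CH(Ph)NH](p-cymene) (5 mol %), i-PrOH, rt
Reagents that add atoms: none
Why: Noyori asymmetric transfer hydrogenation of alkynyl ketones with the divalent ruthenium amido catalyst; reagent control (alkynyl group in the site normally taken by an aryl group) sets C3 and C21, and the esters are not touched.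

**Step 6**
Reactants: 10 the bis(propargylic alcohol)
Product: 11 (3R,5R,6E,10E,12R,14R)-3,14-bis(tert-butyldimethylsilyloxy)-4,4,6,11,13,13-hexamethyl-1,16-bis(trimethylsilyl)hexadeca-6,10-diene-1,15-diyne-5,12-diyl bis[(benzyloxy)acetate]
Conditions: TBSOTf, 2,6-lutidine, CH2Cl2, −78 to 0 °C
Reagents that add atoms: tert-butyldimethylsilyl trifluoromethanesulfonate, CC(C)(C)[Si](C)(C)OS(=O)(=O)C(F)(F)F
Why: Silyl ether formation with a silyl triflate, reactive enough for the neopentyl propargylic alcohols.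

**Step 7**
Reactants: 11 the bis(silyl ether) diyne
Product: 12 (1Z,3S,5R,6E,10E,12R,14S,15Z)-3,14-bis(tert-butyldimethylsilyloxy)-4,4,6,11,13,13-hexamethyl-1,16-bis(trimethylsilyl)hexadeca-1,6,10,15-tetraene-5,12-diyl bis[(benzyloxy)acetate]
Conditions: H2 (1 atm), Pd/CaCO3 poisoned with Pb(OAc)2, quinoline, hexane, rt
Reagents that add atoms: none
Why: Lindlar semi-hydrogenation; syn addition of hydrogen to the silyl alkynes gives the Z-vinylsilanes, while trisubstituted alkenes and benzyl ethers are inert.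

**Step 8**
Reactants: 12 the bis(allylic glycolate)
Product: 15 (2S,3R,6R,7S)-2,7-bis(benzyloxy)-3,6-bis[(2E,5S,6Z)-5-(tert-butyldimethylsilyloxy)-4,4-dimethyl-7-(trimethylsilyl)hepta-2,6-dien-2-yl]octane-1,8-diol, via bis(silyl ketene acetal) 13 (not isolated), via bis(trimethylsilyl ester) 14 (not isolated)
Conditions: LiN(SiMe3)2, Me3SiCl, THF, −78 °C to rt; then LiAlH4, 0 °C
Reagents that add atoms: none
Why: Glycolate Ireland–Claisen rearrangement through the chelation-controlled Z-silyl ketene acetal and a chair transition state with the tert-alkyl group on C5 (C17) equatorial; chirality transfer from the carbinol sets C9 (C13), the enolate geometry sets C8 (C14) syn to it, the new C5=C10 (C17=C18) alkene is E, and the silyl esters are reduced in the same flask.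

**Step 9**
Reactants: 15 the bis(primary alcohol)
Product: 16 (2S,3R,6R,7S)-2,7-bis(benzyloxy)-3,6-bis[(2E,5S,6Z)-5-(tert-butyldimethylsilyloxy)-4,4-dimethyl-7-(trimethylsilyl)hepta-2,6-dien-2-yl]octanedial
Conditions: Dess–Martin periodinane, pyridine, CH2Cl2, 0 °C to rt
Reagents that add atoms: none
Why: Dess–Martin oxidation of primary alcohols under buffered, non-epimerising conditions.

**Step 10**
Reactants: 16 the bis(α-benzyloxy aldehyde)
Product: 17 (3S,4R,7R,8S)-3,8-bis(benzyloxy)-4,7-bis[(2E,5S,6Z)-5-(tert-butyldimethylsilyloxy)-4,4-dimethyl-7-(trimethylsilyl)hepta-2,6-dien-2-yl]deca-1,9-diyne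
Conditions: dimethyl (1-diazo-2-oxopropyl)phosphonate, K2CO3, MeOH, 0 °C to rt
Reagents that add atoms: dimethyl (1-diazo-2-oxopropyl)phosphonate, CC(=O)C(=[N+]=[N-])P(=O)(OC)OC
Why: Ohira–Bestmann homologation of aldehydes to terminal alkynes (C6 and C16 are added); vinylsilanes and silyl ethers tolerate K2CO3/MeOH.

**Step 11**
Reactants: 17 the bis(1,5-enyne)
Product: 18 (3β,8α,14β,21α)-8,14-bis(benzyloxy)-3,21-bis(tert-butyldimethylsilyloxy)-26,27-dinoronocera-1,6,15,19-tetraene (α-onocerin configuration at C5, C9, C10, C13, C17, C18)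
Conditions: Ph3PAuNTf2 (10 mol %), (CF3)2CHOH (4 equiv), CH2Cl2, −20 °C to rt
Reagents that add atoms: none
Why: Cationic monovalent gold activates each terminal alkyne; C5 of the E-C5=C10 alkene attacks the alkyne terminus C6 to close ring B and leave a tertiary cation at C10, which the Z-vinylsilane captures at its silicon-bearing carbon C1 to close ring A, after which loss of the silyl group to hexafluoroisopropanol and protodeauration at C7 release the catalyst. The closest known reaction types are the alkyne-initiated cation–olefin polycyclisation of 1,5-enynes (catalysed by Ph3PAuNTf2-type monovalent gold complexes or by InBr3) and the vinylsilane-terminated cation–olefin cyclisation. Ring B closes 6-endo-dig at the alkyne (endo also at the alkene) and ring A closes 6-endo-trig at the vinylsilane, four rings in all. C5 and C10 (C17 and C18) arise trans from antiperiplanar addition across the E-alkene in a chair–chair array. The alkene face is chosen by C9 (C13) and C8 (C14): only one chair places both the C11 chain and the benzyloxy group equatorial, and the equatorial C3 (C21) silyl ether is matched with it. The step needs 6-endo over 5-endo attack, secured by the fully substituted C10 and the unhindered alkyne terminus, and capture over proton loss, secured by the β-silyl-stabilised ipso attack held in a six-membered chair.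

**Step 12**
Reactants: 18 the bis(benzyl ether) tetraene
Product: 19 (3β,8α,14β,21α)-3,21-bis(tert-butyldimethylsilyloxy)-26,27-dinoronocerane-8,14-diol
Conditions: H2 (1 atm), Pd(OH)2/C, EtOAc, rt
Reagents that add atoms: none
Why: Catalytic hydrogenation of the four cis-disubstituted ring alkenes with concurrent hydrogenolysis of the two benzyl ethers; no stereocentre is created.

**Step 13**
Reactants: 19 the 8,14-diol
Product: 20 (3β,21α)-3,21-bis(tert-butyldimethylsilyloxy)-26,27-dinoronocerane-8,14-dione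
Conditions: Dess–Martin periodinane, pyridine, CH2Cl2, rt
Reagents that add atoms: none
Why: Dess–Martin oxidation of the secondary alcohols; the C9 and C13 side chains stay in the thermodynamically preferred equatorial position next to the ketones.

**Step 14**
Reactants: 20 the 8,14-dione
Product: 21 (3β,21α)-3,21-bis(tert-butyldimethylsilyloxy)-26-noronocer-14(27)-en-8-one
Conditions: Ph3PCH3Br (1.0 equiv), KOt-Bu, toluene, 0 °C to rt; unreacted 20 recycled
Reagents that add atoms: methyltriphenylphosphonium bromide, C[P+](c1ccccc1)(c1ccccc1)c1ccccc1.[Br-]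
Why: Wittig methylenation with one equivalent of ylide; the two ketones are equivalent by symmetry, so either mono-olefin is the same compound and the desymmetrisation is statistical.

**Step 15**
Reactants: 21 the keto olefin
Product: 22 (3β,8β,21α)-3,21-bis(tert-butyldimethylsilyloxy)-8,26-epoxyonocer-14(27)-ene (epoxide oxygen axial, CH2 equatorial)
Conditions: Me3S(O)I, NaH, DMSO/THF, rt
Reagents that add atoms: trimethylsulfoxonium iodide, C[S+](C)(C)=O.[I-]
Why: Corey–Chaykovsky epoxidation; the sulfoxonium ylide delivers CH2 equatorially, away from the axial C10 methyl, so the C8–O bond is axial as needed for backside attack in step 16.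

**Step 16**
Reactants: 22 the epoxy olefin
Product: 23 3,21-bis(tert-butyldimethylsilyl) ether of the target
Conditions: MeAlCl2 (1.2 equiv), CH2Cl2, −78 °C
Reagents that add atoms: none
Why: Lewis acid epoxide-initiated cation–olefin cyclisation with capture by the epoxide oxygen: C27 of the methylene attacks C8 anti to the axial C–O bond (seven-membered ring, C26 becomes axial), and the aluminium alkoxide closes the five-membered ether on the tertiary C14 cation from the less hindered equatorial side, as in ambrox-type closures.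

**Step 17**
Reactants: 23 the bis(silyl ether)
Product: 24 target CNP0223111.1 (14,26-epoxyserratane-3,21-diol, stereochemistry as in the SMILES)
Conditions: HF·pyridine, THF, rt
Reagents that add atoms: none
Why: Fluoride-mediated cleavage of the two hindered secondary silyl ethers; no stereocentre is touched.

**Compound list**

1 | hexa-1,5-diene | C=CCCC=C | starting material
2 | methacrolein | CC(=C)C=O | starting material
3 | (2E,6E)-2,7-dimethylocta-2,6-dienedial | O=C/C(C)=C/CC/C=C(C)/C=O | intermediate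
4 | 1-methoxy-2-methyl-1-(trimethylsilyloxy)prop-1-ene | COC(O[Si](C)(C)C)=C(C)C | starting material
5 | dimethyl (3R,4E,8E,10R)-2,2,4,9,11,11-hexamethyl-3,10-bis(trimethylsilyloxy)dodeca-4,8-dienedioate | COC(=O)C(C)(C)[C@H](O[Si](C)(C)C)/C(C)=C/CC/C=C(C)/[C@@H](O[Si](C)(C)C)C(C)(C)C(=O)OC | intermediate (not isolated)
6 | dimethyl (3R,4E,8E,10R)-3,10-dihydroxy-2,2,4,9,11,11-hexamethyldodeca-4,8-dienedioate | COC(=O)C(C)(C)[C@H](O)/C(C)=C/CC/C=C(C)/[C@@H](O)C(C)(C)C(=O)OC | intermediate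
7 | (3R,4E,8E,10R)-3,10-dihydroxy-N,N'-dimethoxy-N,N',2,2,4,9,11,11-octamethyldodeca-4,8-dienediamide | CON(C)C(=O)C(C)(C)[C@H](O)/C(C)=C/CC/C=C(C)/[C@@H](O)C(C)(C)C(=O)N(C)OC | intermediate (not isolated)
8 | (5R,6E,10E,12R)-5,12-dihydroxy-4,4,6,11,13,13-hexamethyl-1,16-bis(trimethylsilyl)hexadeca-6,10-diene-1,15-diyne-3,14-dione | C[Si](C)(C)C#CC(=O)C(C)(C)[C@H](O)/C(C)=C/CC/C=C(C)/[C@@H](O)C(C)(C)C(=O)C#C[Si](C)(C)C | intermediate
9 | bis[(benzyloxy)acetate] of 8 (5R,12R) | C[Si](C)(C)C#CC(=O)C(C)(C)[C@H](OC(=O)COCc1ccccc1)/C(C)=C/CC/C=C(C)/[C@@H](OC(=O)COCc1ccccc1)C(C)(C)C(=O)C#C[Si](C)(C)C | intermediate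
10 | (3R,5R,6E,10E,12R,14R)-3,14-dihydroxy bis-glycolate diyne | C[Si](C)(C)C#C[C@H](O)C(C)(C)[C@H](OC(=O)COCc1ccccc1)/C(C)=C/CC/C=C(C)/[C@@H](OC(=O)COCc1ccccc1)C(C)(C)[C@@H](O)C#C[Si](C)(C)C | intermediate
11 | (3R,5R,6E,10E,12R,14R)-3,14-bis(tert-butyldimethylsilyloxy) bis-glycolate diyne | C[Si](C)(C)C#C[C@H](O[Si](C)(C)C(C)(C)C)C(C)(C)[C@H](OC(=O)COCc1ccccc1)/C(C)=C/CC/C=C(C)/[C@@H](OC(=O)COCc1ccccc1)C(C)(C)[C@@H](O[Si](C)(C)C(C)(C)C)C#C[Si](C)(C)C | intermediate
12 | (1Z,3S,5R,6E,10E,12R,14S,15Z)-3,14-bis(tert-butyldimethylsilyloxy)-4,4,6,11,13,13-hexamethyl-1,16-bis(trimethylsilyl)hexadeca-1,6,10,15-tetraene-5,12-diyl bis[(benzyloxy)acetate] | C[Si](C)(C)/C=C\[C@H](O[Si](C)(C)C(C)(C)C)C(C)(C)[C@H](OC(=O)COCc1ccccc1)/C(C)=C/CC/C=C(C)/[C@@H](OC(=O)COCc1ccccc1)C(C)(C)[C@@H](O[Si](C)(C)C(C)(C)C)/C=C\[Si](C)(C)C | intermediate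
13 | bis[(Z)-O-trimethylsilyl ketene acetal] of 12 (benzyloxy cis to OSiMe3) | C[Si](C)(C)/C=C\[C@H](O[Si](C)(C)C(C)(C)C)C(C)(C)[C@H](O/C(O[Si](C)(C)C)=C/OCc1ccccc1)/C(C)=C/CC/C=C(C)/[C@@H](O/C(O[Si](C)(C)C)=C/OCc1ccccc1)C(C)(C)[C@@H](O[Si](C)(C)C(C)(C)C)/C=C\[Si](C)(C)C | intermediate (not isolated)
14 | bis(trimethylsilyl) (2S,3R,6R,7S)-2,7-bis(benzyloxy)-3,6-bis[(2E,5S,6Z)-5-(tert-butyldimethylsilyloxy)-4,4-dimethyl-7-(trimethylsilyl)hepta-2,6-dien-2-yl]octanedioate | C[Si](C)(C)/C=C\[C@H](O[Si](C)(C)C(C)(C)C)C(C)(C)/C=C(C)/[C@H]([C@H](OCc1ccccc1)C(=O)O[Si](C)(C)C)CC[C@@H]([C@H](OCc1ccccc1)C(=O)O[Si](C)(C)C)/C(C)=C/C(C)(C)[C@@H](O[Si](C)(C)C(C)(C)C)/C=C\[Si](C)(C)C | intermediate (not isolated)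
15 | (2S,3R,6R,7S)-2,7-bis(benzyloxy)-3,6-bis[(2E,5S,6Z)-5-(tert-butyldimethylsilyloxy)-4,4-dimethyl-7-(trimethylsilyl)hepta-2,6-dien-2-yl]octane-1,8-diol | C[Si](C)(C)/C=C\[C@H](O[Si](C)(C)C(C)(C)C)C(C)(C)/C=C(C)/[C@H]([C@H](OCc1ccccc1)CO)CC[C@@H]([C@H](OCc1ccccc1)CO)/C(C)=C/C(C)(C)[C@@H](O[Si](C)(C)C(C)(C)C)/C=C\[Si](C)(C)C | intermediate
16 | (2S,3R,6R,7S)-2,7-bis(benzyloxy)-3,6-bis[(2E,5S,6Z)-5-(tert-butyldimethylsilyloxy)-4,4-dimethyl-7-(trimethylsilyl)hepta-2,6-dien-2-yl]octanedial | C[Si](C)(C)/C=C\[C@H](O[Si](C)(C)C(C)(C)C)C(C)(C)/C=C(C)/[C@H]([C@H](OCc1ccccc1)C=O)CC[C@@H]([C@H](OCc1ccccc1)C=O)/C(C)=C/C(C)(C)[C@@H](O[Si](C)(C)C(C)(C)C)/C=C\[Si](C)(C)C | intermediate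
17 | (3S,4R,7R,8S)-3,8-bis(benzyloxy)-4,7-bis[(2E,5S,6Z)-5-(tert-butyldimethylsilyloxy)-4,4-dimethyl-7-(trimethylsilyl)hepta-2,6-dien-2-yl]deca-1,9-diyne | C[Si](C)(C)/C=C\[C@H](O[Si](C)(C)C(C)(C)C)C(C)(C)/C=C(C)/[C@H]([C@H](OCc1ccccc1)C#C)CC[C@@H]([C@H](OCc1ccccc1)C#C)/C(C)=C/C(C)(C)[C@@H](O[Si](C)(C)C(C)(C)C)/C=C\[Si](C)(C)C | intermediate
18 | (3β,8α,14β,21α)-8,14-bis(benzyloxy)-3,21-bis(tert-butyldimethylsilyloxy)-26,27-dinoronocera-1,6,15,19-tetraene | CC1(C)[C@@H](O[Si](C)(C)C(C)(C)C)C=C[C@@]2(C)[C@H]1C=C[C@@H](OCc3ccccc3)[C@@H]2CC[C@H]1[C@H](OCc2ccccc2)C=C[C@H]2C(C)(C)[C@@H](O[Si](C)(C)C(C)(C)C)C=C[C@]12C | intermediate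
19 | (3β,8α,14β,21α)-3,21-bis(tert-butyldimethylsilyloxy)-26,27-dinoronocerane-8,14-diol | CC1(C)[C@@H](O[Si](C)(C)C(C)(C)C)CC[C@@]2(C)[C@H]1CC[C@@H](O)[C@@H]2CC[C@H]1[C@H](O)CC[C@H]2C(C)(C)[C@@H](O[Si](C)(C)C(C)(C)C)CC[C@]12C | intermediate
20 | (3β,21α)-3,21-bis(tert-butyldimethylsilyloxy)-26,27-dinoronocerane-8,14-dione | CC1(C)[C@@H](O[Si](C)(C)C(C)(C)C)CC[C@@]2(C)[C@H]1CCC(=O)[C@@H]2CC[C@H]1C(=O)CC[C@H]2C(C)(C)[C@@H](O[Si](C)(C)C(C)(C)C)CC[C@]12C | intermediate
21 | (3β,21α)-3,21-bis(tert-butyldimethylsilyloxy)-26-noronocer-14(27)-en-8-one | CC1(C)[C@@H](O[Si](C)(C)C(C)(C)C)CC[C@@]2(C)[C@H]1CCC(=O)[C@@H]2CC[C@H]1C(=C)CC[C@H]2C(C)(C)[C@@H](O[Si](C)(C)C(C)(C)C)CC[C@]12C | intermediate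
22 | (3β,8β,21α)-3,21-bis(tert-butyldimethylsilyloxy)-8,26-epoxyonocer-14(27)-ene | CC1(C)[C@@H](O[Si](C)(C)C(C)(C)C)CC[C@@]2(C)[C@H]1CC[C@@]3(CO3)[C@@H]2CC[C@H]1C(=C)CC[C@H]2C(C)(C)[C@@H](O[Si](C)(C)C(C)(C)C)CC[C@]12C | intermediate
23 | 3,21-bis(tert-butyldimethylsilyl) ether of the target | CC1(C)[C@@H](O[Si](C)(C)C(C)(C)C)CC[C@@]2(C)[C@H]1CC[C@]13CO[C@@]4(CC[C@H]5C(C)(C)[C@@H](O[Si](C)(C)C(C)(C)C)CC[C@]5(C)[C@H]4CC[C@@H]12)C3 | intermediate
24 | CNP0223111.1 (14,26-epoxyserratane-3,21-diol) | CC1(C)[C@@H](O)CC[C@@]2(C)[C@H]1CC[C@]13CO[C@@]4(CC[C@H]5C(C)(C)[C@@H](O)CC[C@]5(C)[C@H]4CC[C@@H]12)C3 | target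

**Step count and risks**

Total step count: 17. Longest linear sequence: 17 steps (hexa-1,5-diene 1 to target 24; the route is linear and two-directional).

Steps most likely to fail:

Step 11. The C10 cation may lose a proton before the vinylsilane captures it, attack may go 5-endo through a cyclopropyl gold carbene, the propargylic benzyl ether may transfer hydride to the activated alkyne, or the two chair transition states may be poorly discriminated. The fallback is an aldehyde-initiated (Prins-type) cation–olefin bicyclisation that forms the same ring B bond. It sets out from 17: anti-Markovnikov hydration of both alkynes (disiamylborane, then NaOH/H2O2) gives (3R,4R,7R,8R)-3,8-bis(benzyloxy)-4,7-bis[(2E,5S,6Z)-5-(tert-butyldimethylsilyloxy)-4,4-dimethyl-7-(trimethylsilyl)hepta-2,6-dien-2-yl]decanedial F1. MeAlCl2 (CH2Cl2, −78 °C) then lets each aldehyde carbon (C6) take up C5 of the alkene, with vinylsilane capture as before, to give (3β,8α,14β,21α)-8,14-bis(benzyloxy)-3,21-bis(tert-butyldimethylsilyloxy)-26,27-dinoronocera-1,19-diene-6,16-diol F2. The extra hydroxyls are removed by Barton–McCombie deoxygenation through the bis(S-methyl xanthate) F3 (NaH, CS2, MeI) to (3β,8α,14β,21α)-8,14-bis(benzyloxy)-3,21-bis(tert-butyldimethylsilyloxy)-26,27-dinoronocera-1,19-diene F4 (Bu3SnH, AIBN, toluene, 90 °C). Hydrogenation under the conditions of step 12 brings F4 back to the route at 19.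

Step 16. Ionisation of the 1,1-disubstituted epoxide may end in a 1,2-hydride shift (aldehyde) or proton loss faster than the seven-membered ring closes. The fallback separates C–C from C–O bond formation and sets out from 22. Trivalent titanium (Cp2TiCl from Cp2TiCl2 and Zn, THF, rt) opens the epoxide homolytically to the tertiary C8 radical, which adds 7-endo to the C14=C27 methylene; β-hydride loss from the titanium-trapped C14 radical gives (3β,21α)-3,21-bis(tert-butyldimethylsilyloxy)serrat-14-en-26-ol F5. Camphorsulfonic acid (CH2Cl2, rt) then adds the C26 hydroxyl to the protonated trisubstituted alkene (Markovnikov, five-membered ether) and returns to the route at 23.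

Step 3. The metal aldolates may undergo retro-aldol cleavage, or the acetylide may add twice at the hindered acyl carbon. The fallback brings the ynone in with the aldol donor and sets out from 3. 4-Methyl-1-(trimethylsilyl)pent-1-yn-3-one F6 (from isobutyryl chloride and bis(trimethylsilyl)acetylene, AlCl3) is converted into 4-methyl-1-(trimethylsilyl)-3-(trimethylsilyloxy)pent-3-en-1-yne F7 (Me3SiOTf, Et3N). Mukaiyama aldol addition of two molecules of F7 to 3 with the promoter of step 2 gives the bis(trimethylsilyl ether) of 8 F8, and acidic work-up returns to the route at 8.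

**Further compounds**

F1 | step 11 | (3R,4R,7R,8R)-3,8-bis(benzyloxy)-4,7-bis[(2E,5S,6Z)-5-(tert-butyldimethylsilyloxy)-4,4-dimethyl-7-(trimethylsilyl)hepta-2,6-dien-2-yl]decanedial | C[Si](C)(C)/C=C\[C@H](O[Si](C)(C)C(C)(C)C)C(C)(C)/C=C(C)/[C@H]([C@H](OCc1ccccc1)CC=O)CC[C@@H]([C@H](OCc1ccccc1)CC=O)/C(C)=C/C(C)(C)[C@@H](O[Si](C)(C)C(C)(C)C)/C=C\[Si](C)(C)C
F2 | step 11 | (3β,8α,14β,21α)-8,14-bis(benzyloxy)-3,21-bis(tert-butyldimethylsilyloxy)-26,27-dinoronocera-1,19-diene-6,16-diol (hydroxyls equatorial) | CC1(C)[C@@H](O[Si](C)(C)C(C)(C)C)C=C[C@@]2(C)[C@H]1[C@@H](O)C[C@@H](OCc3ccccc3)[C@@H]2CC[C@H]1[C@H](OCc2ccccc2)C[C@H](O)[C@H]2C(C)(C)[C@@H](O[Si](C)(C)C(C)(C)C)C=C[C@]12C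
F3 | step 11 | 6,16-bis(O-alkyl S-methyl dithiocarbonate) of F2 | CC1(C)[C@@H](O[Si](C)(C)C(C)(C)C)C=C[C@@]2(C)[C@H]1[C@@H](OC(=S)SC)C[C@@H](OCc3ccccc3)[C@@H]2CC[C@H]1[C@H](OCc2ccccc2)C[C@H](OC(=S)SC)[C@H]2C(C)(C)[C@@H](O[Si](C)(C)C(C)(C)C)C=C[C@]12C
F4 | step 11 | (3β,8α,14β,21α)-8,14-bis(benzyloxy)-3,21-bis(tert-butyldimethylsilyloxy)-26,27-dinoronocera-1,19-diene | CC1(C)[C@@H](O[Si](C)(C)C(C)(C)C)C=C[C@@]2(C)[C@H]1CC[C@@H](OCc3ccccc3)[C@@H]2CC[C@H]1[C@H](OCc2ccccc2)CC[C@H]2C(C)(C)[C@@H](O[Si](C)(C)C(C)(C)C)C=C[C@]12C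
F5 | step 16 | (3β,21α)-3,21-bis(tert-butyldimethylsilyloxy)serrat-14-en-26-ol | CC1(C)[C@@H](O[Si](C)(C)C(C)(C)C)CC[C@@]2(C)[C@H]1CC[C@@]1(CO)CC3=CC[C@H]4C(C)(C)[C@@H](O[Si](C)(C)C(C)(C)C)CC[C@]4(C)[C@H]3CC[C@@H]12
F6 | step 3 | 4-methyl-1-(trimethylsilyl)pent-1-yn-3-one | CC(C)C(=O)C#C[Si](C)(C)C
F7 | step 3 | 4-methyl-1-(trimethylsilyl)-3-(trimethylsilyloxy)pent-3-en-1-yne | CC(C)=C(O[Si](C)(C)C)C#C[Si](C)(C)C
F8 | step 3 | (5R,6E,10E,12R)-4,4,6,11,13,13-hexamethyl-1,16-bis(trimethylsilyl)-5,12-bis(trimethylsilyloxy)hexadeca-6,10-diene-1,15-diyne-3,14-dione | C[Si](C)(C)C#CC(=O)C(C)(C)[C@H](O[Si](C)(C)C)/C(C)=C/CC/C=C(C)/[C@@H](O[Si](C)(C)C)C(C)(C)C(=O)C#C[Si](C)(C)C
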